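## The problem

(+)-8-Methoxyisolariciresinol (24) is a 1-aryltetralin cyclolignan. A benzene ring with H at C5, OMe at C6, OH at C7 and OMe at C8 is fused to a six-membered carbocycle that carries a guaiacyl group on C1, hydroxymethyl groups on C2 (C9') and C3 (C9), and a CH2 at C4. The three contiguous stereocentres are (1S,2R,3R), all-trans, so the C1 aryl group is cis to the C3 substituent.

C3 has no activating neighbour and cannot be corrected once made, so it is the place to bring in absolute configuration. C2 can be kept epimerisable by holding C9' at the aldehyde level, and it will then follow C3 into the trans arrangement. C1 is the hard centre: it is doubly benzylic and its aryl group must end next to the C8 methoxy group in the peri position.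

The two free phenols sit on electron-rich rings that oxidise easily, and the 1,4-diol closes to a tetrahydrofuran under strong acid, so the last steps must be neutral and reductive. The C6/C7/C8 oxygen pattern must be placed without ambiguity.

The feature that the plan uses is this: C1 is benzylic and para to the 4-hydroxyl of the guaiacyl ring, which makes it a latent p-quinone methide carbon. C2 is the α-carbon of C9' when C9' is an aldehyde. C3, C4, C4a and C8a hold these two carbons in a six-membered array.

## Retrosynthesis

**24 back to 22 (no skeletal bond cut).** The two benzyl ethers of 23 (on O7 and on O9) come off in one hydrogenolysis, and the C9' alcohol of 23 comes from the aldehyde 22 by borohydride reduction. Reducing before hydrogenolysis freezes C2 and keeps the aldehyde away from palladium. Benzyl is chosen for both oxygens so that a single neutral step ends the synthesis.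

**22 back to 20 (cut C1–C2).** This is the disconnection that carries the plan. The neighbouring cuts are C1–C8a (Friedel–Crafts) and C4–C4a (arene alkylation). Cutting C1–C2 instead makes a bond between two carbons that are both activated by groups the target already has: the para-hydroxyl turns C1 into a quinone methide carbon and the C9' aldehyde turns C2 into an enamine carbon. The precursor 20 is an open-chain aldehyde with one stereocentre (C3) and a p-hydroxybenzhydrol whose configuration does not matter. The forward reaction must close a 6-exo ring, set C2 trans to C3 and set C1 cis to the C3 substituent.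

**20 back to 17 (functional-group changes only).** The phenol of 20 is unmasked from the silyl ether 19 and the aldehyde carbon C9' of 19 is the internal carbon of a terminal alkene in 17. The alkene is inert to organolithium chemistry, and the silyl ether protects the guaiacol from periodate during the cleavage. This order puts the sensitive pairing of free phenol, ionisable carbinol and aldehyde in a single compound, 20, just before it is used.

**17 back to 13 and 15 (cut C1–C8a).** The benzhydrol is made by adding the aryllithium 16, formed from bromide 13, to silylated vanillin 15, which is made from vanillin 14. Bromine fixes C8a on the only type of free ring position, so the oxygen pattern cannot be scrambled. The carbinol forms as both epimers, which is acceptable because C1 becomes trigonal in the key step.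

**13 back to 10 (functional-group changes only).** Bromide 13 comes from ring bromination of benzyl ether 12, which comes from alcohol 11, the reduction product of imide 10. The two free ring positions of 12 are equivalent by rotation, so monobromination can give only one product.

**10 back to 8 and 4 (cut C3–C4).** The C3 centre is set by alkylating the enolate 9 of pent-4-enoyl imide 8 with benzyl bromide 4. Imide 8 comes from auxiliary 5 and pent-4-enoic acid 6 through the mixed anhydride 7. Bromide 4 comes from syringaldehyde 1 through ether 2 and alcohol 3. The (R)-auxiliary is required: it gives (2S) in 10, 11, 12, 13 and 17, and this same arrangement is named (3R) in 18, 19 and 20 only because the priority of the chain arms changes when the alkene is oxidised. This cut is preferred to the reverse pairing (arylpropanoyl imide plus allyl halide) because that route would need an extra chain-building sequence on the arene.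

## Roads not taken

**Alternative 1:** Itaconate [3+3] annulation. The cut removes C1–C2 and C4–C4a together. The benzhydryl sulfone A1 would lose sulfinate under a chiral phase-transfer base to give its quinone methide. The dienolate of dimethyl itaconate A2 would add through its α-carbon to form C1–C2. The phenoxide of the second ring would then add through its para carbon C4a to the acrylate terminus and close the ring to diester A3.
- Merits: one step makes the ring, two bonds and all three centres; no protecting groups are needed; C2 and C3 are both α to esters and settle all-trans; A3 is one hydride reduction from 24. In step count and protecting-group economy this road is clearly better than the chosen one, perhaps by half.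
- Weak points: the absolute configuration rests entirely on ion-pair recognition of a transient, unhindered quinone methide in an intermolecular step. Because C2 and C3 equilibrate, any error at C1 lowers enantiopurity and does not give separable diastereomers. The dienolate must react at its α- and not its γ-carbon. The second bond needs a phenoxide to alkylate at carbon with a plain acrylate, which is a reversible dearomatising addition. A1 has its benzhydryl carbon meta to the ring hydroxyl, where simple electrophilic substitution of the parent phenol does not put it, so A1 needs a directed synthesis of its own.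
- What the chosen plan sets against the shorter route: a C3 centre of secured configuration (auxiliary, diastereomers separable at 10), an intramolecular 6-exo closure, and routine chemistry everywhere else.

**Alternative 2:** Aryne insertion into a cyclobutanone. The cut removes C4–C4a and C1–C8a. Fluoride would release the aryne from silyl triflate A5. The sulfonyl-stabilised enolate carbon of cyclobutanone A4 would add at C4a, the aryl anion at C8a would attack the ketone, and the strained alkoxide would fragment to tetralone A6.
- Merits: a convergent union of the arene with a four-carbon unit; the 2,3-trans relation is fixed in a small ring beforehand; the methoxy group next to the aryne steers the addition the right way; no acid-labile benzhydrol is carried. In these respects it is as good as or better than the chosen plan.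
- Weak points: A6 lacks the guaiacyl group and the C1 centre. Aryl addition to the ketone, benzylic deoxygenation with control of C1 against the peri methoxy group, desulfonylation and deprotection must all follow. C1 would be set late, by hydride delivery, with no better control than in the chosen plan. Enantiopure A4 is a strained, acidic β-keto sulfone that needs a multistep synthesis, and A5 is a hexasubstituted benzene.
- What the chosen plan sets against it: the aryl group is in place before ring closure, C1 and C2 form in the closing event, only two steps follow the closure, and the starting materials are two cheap aldehydes and one acid.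

**Alternative 3:** Oxetane opening by the phenol ring. The cut removes C4–C4a. Acid would activate the oxetane of A7, and the free-phenol ring would attack one of the two oxetane CH2 groups through C4a (6-exo-tet), giving tetralin A8 and releasing the C9 hydroxyl.
- Merits: the closure creates only C3, chosen between two diastereotopic CH2 groups through a chair with C1 and C2 already fixed. No new benzylic centre forms under peri strain and the nucleophile is the native C7 phenol ring. The stereochemical outcome of this closure is more predictable than that of step 13.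
- Weak points: the difficulty moves into the precursor. A7 needs an acyclic diarylmethine centre at C1 bearing two similar electron-rich rings, set together with C2 in an open chain, plus the installation of the oxetane. The guaiacyl ring must be deactivated as a mesylate so that it does not compete for the oxetane. Mesylate and pivalate removal add steps after A8.
- What the chosen plan sets against the safer closure: the precursor 20 has one stereocentre, made by standard auxiliary chemistry, and every step before the closure is routine.

Key step: step 13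

## Route

Assumption: the carbinol carbon of 17, 18, 19 and 20 is carried as a mixture of both epimers, because it becomes trigonal in step 13. The (R)-auxiliary 5 and the (R)-prolinol ether catalyst are bought.

Step 1
Reactants: 1 syringaldehyde
Product: 2 4-(benzyloxy)-3,5-dimethoxybenzaldehyde
Conditions: BnBr, K2CO3, DMF, 60 °C
Reagents that add atoms: benzyl bromide, BrCc1ccccc1
Why: Williamson ether synthesis on the phenoxide; the aldehyde is inert to carbonate and the hindered phenol still alkylates cleanly in DMF.

Step 2
Reactants: 2 4-(benzyloxy)-3,5-dimethoxybenzaldehyde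
Product: 3 [4-(benzyloxy)-3,5-dimethoxyphenyl]methanol
Conditions: NaBH4, MeOH/THF, 0 °C
Reagents that add atoms: none
Why: Borohydride reduction of an aryl aldehyde; nothing else in the molecule is reducible.

Step 3
Reactants: 3 [4-(benzyloxy)-3,5-dimethoxyphenyl]methanol
Product: 4 2-(benzyloxy)-5-(bromomethyl)-1,3-dimethoxybenzene
Conditions: PBr3, CH2Cl2, 0 °C; used fresh
Reagents that add atoms: phosphorus tribromide, BrP(Br)Br
Why: Conversion of a benzylic alcohol to the bromide through its phosphite ester; the aryl benzyl ether survives short exposure at 0 °C and the reactive bromide is used without storage.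

Step 4
Reactants: 5 (4R)-4-benzyl-1,3-oxazolidin-2-one; 6 pent-4-enoic acid
Product: 8 (4R)-4-benzyl-3-(pent-4-enoyl)-1,3-oxazolidin-2-one, via mixed pivalic anhydride 7 (not isolated)
Conditions: PivCl, Et3N, THF, −20 °C; then LiCl, 5, −20 °C → rt
Reagents that add atoms: none
Why: N-acylation of an Evans auxiliary through the mixed pivalic anhydride with LiCl activation; attack occurs at the unhindered pentenoyl carbonyl.

Step 5
Reactants: 8 (4R)-4-benzyl-3-(pent-4-enoyl)-1,3-oxazolidin-2-one; 4 2-(benzyloxy)-5-(bromomethyl)-1,3-dimethoxybenzene
Product: 10 (4R)-4-benzyl-3-[(2S)-2-{[4-(benzyloxy)-3,5-dimethoxyphenyl]methyl}pent-4-enoyl]-1,3-oxazolidin-2-one, via sodium Z-enolate 9 (not isolated)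
Conditions: NaHMDS, THF, −78 °C; then 4, −78 → −30 °C
Reagents that add atoms: none
Why: Evans asymmetric alkylation; the chelated Z-enolate is attacked by the benzylic bromide on the face opposite the C4 benzyl group of the (R)-auxiliary, which sets the future C3 as (2S) here, and the minor diastereomer can be removed by chromatography.

Step 6
Reactants: 10 (4R)-4-benzyl-3-[(2S)-2-{[4-(benzyloxy)-3,5-dimethoxyphenyl]methyl}pent-4-enoyl]-1,3-oxazolidin-2-one
Product: 11 (2S)-2-{[4-(benzyloxy)-3,5-dimethoxyphenyl]methyl}pent-4-en-1-ol
Conditions: LiBH4, H2O (1 equiv), Et2O, 0 °C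
Reagents that add atoms: none
Why: Reductive removal of the oxazolidinone with lithium borohydride gives the primary alcohol without touching the stereocentre, and auxiliary 5 is recovered.

Step 7
Reactants: 11 (2S)-2-{[4-(benzyloxy)-3,5-dimethoxyphenyl]methyl}pent-4-en-1-ol
Product: 12 2-(benzyloxy)-5-[(2S)-2-[(benzyloxy)methyl]pent-4-en-1-yl]-1,3-dimethoxybenzene
Conditions: NaH, BnBr, Bu4NI (cat.), THF/DMF, 0 °C → rt
Reagents that add atoms: benzyl bromide, BrCc1ccccc1
Why: Williamson benzylation of a primary alkoxide; the O9 benzyl ether matches the O7 benzyl ether so that both leave in the last step.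

Step 8
Reactants: 12 2-(benzyloxy)-5-[(2S)-2-[(benzyloxy)methyl]pent-4-en-1-yl]-1,3-dimethoxybenzene
Product: 13 4-(benzyloxy)-1-[(2S)-2-[(benzyloxy)methyl]pent-4-en-1-yl]-2-bromo-3,5-dimethoxybenzene
Conditions: NBS (1.05 equiv), MeCN, 0 °C, dark
Reagents that add atoms: N-bromosuccinimide, O=C1CCC(=O)N1Br
Why: Electrophilic aromatic bromination with NBS in acetonitrile; the only free ring positions are two equivalent ones ortho and para to methoxy groups, the first bromine deactivates the ring toward a second, and an isolated monosubstituted alkene reacts far more slowly than the trialkoxyarene under these polar, non-radical conditions.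

Step 9
Reactants: 14 vanillin
Product: 15 4-[(tert-butyldimethylsilyl)oxy]-3-methoxybenzaldehyde
Conditions: TBSCl, imidazole, CH2Cl2, rt
Reagents that add atoms: tert-butyldimethylsilyl chloride, CC(C)(C)[Si](C)(C)Cl
Why: Silylation of a phenol; the silyl ether removes the acidic proton before the organolithium step and shields the guaiacol from periodate in step 11.

Step 10
Reactants: 13 4-(benzyloxy)-1-[(2S)-2-[(benzyloxy)methyl]pent-4-en-1-yl]-2-bromo-3,5-dimethoxybenzene; 15 4-[(tert-butyldimethylsilyl)oxy]-3-methoxybenzaldehyde
Product: 17 {3-(benzyloxy)-6-[(2S)-2-[(benzyloxy)methyl]pent-4-en-1-yl]-2,4-dimethoxyphenyl}{4-[(tert-butyldimethylsilyl)oxy]-3-methoxyphenyl}methanol (both carbinol epimers), via aryllithium 16 (not isolated)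
Conditions: n-BuLi, THF, −78 °C, 15 min; then 15, −78 → −40 °C; then H2O
Reagents that add atoms: none
Why: Bromine–lithium exchange followed by 1,2-addition to a non-enolisable aryl aldehyde forms C1–C8a; at −78 °C exchange is much faster than benzylic deprotonation or 6-exo carbolithiation of the remote alkene, and the new carbinol centre needs no control.

Step 11
Reactants: 17 {3-(benzyloxy)-6-[(2S)-2-[(benzyloxy)methyl]pent-4-en-1-yl]-2,4-dimethoxyphenyl}{4-[(tert-butyldimethylsilyl)oxy]-3-methoxyphenyl}methanol (both carbinol epimers)
Product: 19 (3R)-3-[(benzyloxy)methyl]-4-{4-(benzyloxy)-2-[{4-[(tert-butyldimethylsilyl)oxy]-3-methoxyphenyl}(hydroxy)methyl]-3,5-dimethoxyphenyl}butanal (both carbinol epimers), via vicinal diol 18 (not isolated)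
Conditions: OsO4 (2 mol%), NaIO4, 2,6-lutidine, dioxane/H2O (3:1), rt
Reagents that add atoms: osmium tetroxide, O=[Os](=O)(=O)=O (catalytic; its oxygen is replaced from sodium periodate, [Na+].[O-]I(=O)(=O)=O)
Why: Lemieux–Johnson cleavage (dihydroxylation, then periodate scission) of the only alkene gives the C9' aldehyde; lutidine keeps the medium neutral for the acid-labile benzhydrol, the silylated phenol is not attacked by periodate, and the stereocentre is untouched (its descriptor changes from S to R only through the priority change).

Step 12
Reactants: 19 (3R)-3-[(benzyloxy)methyl]-4-{4-(benzyloxy)-2-[{4-[(tert-butyldimethylsilyl)oxy]-3-methoxyphenyl}(hydroxy)methyl]-3,5-dimethoxyphenyl}butanal (both carbinol epimers)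
Product: 20 (3R)-3-[(benzyloxy)methyl]-4-{4-(benzyloxy)-2-[hydroxy(4-hydroxy-3-methoxyphenyl)methyl]-3,5-dimethoxyphenyl}butanal (both carbinol epimers)
Conditions: TBAF, AcOH, THF, 0 °C; neutral work-up, used at once
Reagents that add atoms: none
Why: Fluoride cleavage of an aryl silyl ether, which is fast even when buffered; acetic acid keeps the phenoxide protonated so that neither aldol chemistry of the aldehyde nor base-induced loss of the carbinol hydroxyl sets in.

Step 13
Reactants: 20 (3R)-3-[(benzyloxy)methyl]-4-{4-(benzyloxy)-2-[hydroxy(4-hydroxy-3-methoxyphenyl)methyl]-3,5-dimethoxyphenyl}butanal (both carbinol epimers)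
Product: 22 (1S,2R,3R)-7-(benzyloxy)-3-[(benzyloxy)methyl]-1-(4-hydroxy-3-methoxyphenyl)-6,8-dimethoxy-1,2,3,4-tetrahydronaphthalene-2-carbaldehyde, via quinone methide enamine 21 (not isolated)
Conditions: (R)-α,α-diphenylprolinol TMS ether (20 mol%), PhCO2H (40 mol%), CH2Cl2 (0.02 M), 0 °C → rt
Reagents that add atoms: none
Why: This is an enamine-catalysed intramolecular 1,6-addition to a p-quinone methide (organocatalytic aldehyde α-alkylation); the closest known reactions are the prolinol-ether-catalysed addition of aldehydes to p-quinone methides and the amine-catalysed SN1-type alkylation of aldehydes by benzhydrols. The carbinol of 20 is a 2,4-dialkoxy-4'-hydroxybenzhydrol, as acid-labile as a benzhydryl linker, so benzoic acid should ionise either epimer and loss of water gives the guaiacyl quinone methide, while the amine converts the aldehyde into its E-enamine; both reactive ends are then present in 21. The enamine carbon C2 adds to the exocyclic carbon C1 in a 6-exo-trig closure through a chair-like array of C1, C2, C3, C4, C4a and C8a; the guaiacyl ring rearomatises and the water formed hydrolyses the iminium ion to release 22 and the catalyst. C2 is controlled by C3: the benzyloxymethyl group sits equatorial and the enamine arm takes the equatorial place beside it (2,3-trans); the (R)-catalyst leaves open exactly this enamine face, so catalyst and substrate are matched, and because C2 stays α to the aldehyde any cis material can equilibrate to trans through the same enamine. C1 is controlled by the chair: the quinone methide ring takes the pseudo-equatorial side with H1 and H2 anti, which puts the aryl group cis to the C3 substituent. The one selectivity the step must deliver is therefore the 1,3-cis relation of C1 to C3; it rests on an early transition state in which the di-ortho-substituted arene is twisted out of the quinone methide plane and the C8 methoxy group is still remote from the incoming ring. High dilution keeps the quinone methide from capturing a second molecule.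

Step 14
Reactants: 22 (1S,2R,3R)-7-(benzyloxy)-3-[(benzyloxy)methyl]-1-(4-hydroxy-3-methoxyphenyl)-6,8-dimethoxy-1,2,3,4-tetrahydronaphthalene-2-carbaldehyde
Product: 23 4-[(1S,2R,3R)-7-(benzyloxy)-3-[(benzyloxy)methyl]-2-(hydroxymethyl)-6,8-dimethoxy-1,2,3,4-tetrahydronaphthalen-1-yl]-2-methoxyphenol
Conditions: NaBH4, MeOH, 0 °C
Reagents that add atoms: none
Why: Borohydride reduction of the aldehyde at low temperature is faster than enolisation, so the C2 configuration is frozen as the C9' alcohol.

Step 15
Reactants: 23 4-[(1S,2R,3R)-7-(benzyloxy)-3-[(benzyloxy)methyl]-2-(hydroxymethyl)-6,8-dimethoxy-1,2,3,4-tetrahydronaphthalen-1-yl]-2-methoxyphenol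
Product: 24 (+)-8-methoxyisolariciresinol
Conditions: H2 (1 atm), 10% Pd/C, EtOAc/EtOH, rt
Reagents that add atoms: none
Why: Catalytic hydrogenolysis removes the aryl and the alkyl benzyl ether together under neutral conditions that spare the phenols, the three stereocentres and the 1,4-diol.

## Compound list

1 | syringaldehyde (4-hydroxy-3,5-dimethoxybenzaldehyde) | COc1cc(C=O)cc(OC)c1O | starting material
2 | 4-(benzyloxy)-3,5-dimethoxybenzaldehyde | COc1cc(C=O)cc(OC)c1OCc1ccccc1 | intermediate
3 | [4-(benzyloxy)-3,5-dimethoxyphenyl]methanol | COc1cc(CO)cc(OC)c1OCc1ccccc1 | intermediate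
4 | 2-(benzyloxy)-5-(bromomethyl)-1,3-dimethoxybenzene | COc1cc(CBr)cc(OC)c1OCc1ccccc1 | intermediate
5 | (4R)-4-benzyl-1,3-oxazolidin-2-one | O=C1N[C@H](Cc2ccccc2)CO1 | starting material
6 | pent-4-enoic acid | C=CCCC(=O)O | starting material
7 | pent-4-enoic pivalic anhydride (not isolated) | C=CCCC(=O)OC(=O)C(C)(C)C | intermediate
8 | (4R)-4-benzyl-3-(pent-4-enoyl)-1,3-oxazolidin-2-one | C=CCCC(=O)N1[C@H](Cc2ccccc2)COC1=O | intermediate
9 | sodium (Z)-enolate of 8 (not isolated) | C=CC/C=C(\[O-])N1[C@H](Cc2ccccc2)COC1=O.[Na+] | intermediate
10 | (4R)-4-benzyl-3-[(2S)-2-{[4-(benzyloxy)-3,5-dimethoxyphenyl]methyl}pent-4-enoyl]-1,3-oxazolidin-2-one | C=CC[C@@H](Cc1cc(OC)c(OCc2ccccc2)c(OC)c1)C(=O)N1[C@H](Cc2ccccc2)COC1=O | intermediate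
11 | (2S)-2-{[4-(benzyloxy)-3,5-dimethoxyphenyl]methyl}pent-4-en-1-ol | C=CC[C@@H](Cc1cc(OC)c(OCc2ccccc2)c(OC)c1)CO | intermediate
12 | 2-(benzyloxy)-5-[(2S)-2-[(benzyloxy)methyl]pent-4-en-1-yl]-1,3-dimethoxybenzene | C=CC[C@@H](Cc1cc(OC)c(OCc2ccccc2)c(OC)c1)COCc1ccccc1 | intermediate
13 | 4-(benzyloxy)-1-[(2S)-2-[(benzyloxy)methyl]pent-4-en-1-yl]-2-bromo-3,5-dimethoxybenzene | C=CC[C@@H](Cc1cc(OC)c(OCc2ccccc2)c(OC)c1Br)COCc1ccccc1 | intermediate
14 | vanillin (4-hydroxy-3-methoxybenzaldehyde) | COc1cc(C=O)ccc1O | starting material
15 | 4-[(tert-butyldimethylsilyl)oxy]-3-methoxybenzaldehyde | COc1cc(C=O)ccc1O[Si](C)(C)C(C)(C)C | intermediate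
16 | aryllithium from 13, lithium in place of bromine (not isolated) | C=CC[C@@H](Cc1cc(OC)c(OCc2ccccc2)c(OC)c1[Li])COCc1ccccc1 | intermediate
17 | {3-(benzyloxy)-6-[(2S)-2-[(benzyloxy)methyl]pent-4-en-1-yl]-2,4-dimethoxyphenyl}{4-[(tert-butyldimethylsilyl)oxy]-3-methoxyphenyl}methanol (both carbinol epimers) | C=CC[C@@H](Cc1cc(OC)c(OCc2ccccc2)c(OC)c1C(O)c1ccc(O[Si](C)(C)C(C)(C)C)c(OC)c1)COCc1ccccc1 | intermediate
18 | (4R)-4-[(benzyloxy)methyl]-5-{4-(benzyloxy)-2-[{4-[(tert-butyldimethylsilyl)oxy]-3-methoxyphenyl}(hydroxy)methyl]-3,5-dimethoxyphenyl}pentane-1,2-diol (epimers at C2 and at the carbinol; not isolated) | OCC(O)C[C@@H](Cc1cc(OC)c(OCc2ccccc2)c(OC)c1C(O)c1ccc(O[Si](C)(C)C(C)(C)C)c(OC)c1)COCc1ccccc1 | intermediate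
19 | (3R)-3-[(benzyloxy)methyl]-4-{4-(benzyloxy)-2-[{4-[(tert-butyldimethylsilyl)oxy]-3-methoxyphenyl}(hydroxy)methyl]-3,5-dimethoxyphenyl}butanal (both carbinol epimers) | O=CC[C@@H](Cc1cc(OC)c(OCc2ccccc2)c(OC)c1C(O)c1ccc(O[Si](C)(C)C(C)(C)C)c(OC)c1)COCc1ccccc1 | intermediate
20 | (3R)-3-[(benzyloxy)methyl]-4-{4-(benzyloxy)-2-[hydroxy(4-hydroxy-3-methoxyphenyl)methyl]-3,5-dimethoxyphenyl}butanal (both carbinol epimers) | O=CC[C@@H](Cc1cc(OC)c(OCc2ccccc2)c(OC)c1C(O)c1ccc(O)c(OC)c1)COCc1ccccc1 | intermediate
21 | quinone methide E-enamine formed from 20 and (R)-α,α-diphenylprolinol TMS ether (not isolated) | O=C1C=CC(=Cc2c(C[C@@H](COCc3ccccc3)/C=C/N3CCC[C@@H]3C(O[Si](C)(C)C)(c3ccccc3)c3ccccc3)cc(OC)c(OCc3ccccc3)c2OC)C=C1OC | intermediate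
22 | (1S,2R,3R)-7-(benzyloxy)-3-[(benzyloxy)methyl]-1-(4-hydroxy-3-methoxyphenyl)-6,8-dimethoxy-1,2,3,4-tetrahydronaphthalene-2-carbaldehyde | COc1cc([C@H]2c3c(cc(OC)c(OCc4ccccc4)c3OC)C[C@@H](COCc3ccccc3)[C@@H]2C=O)ccc1O | intermediate
23 | 4-[(1S,2R,3R)-7-(benzyloxy)-3-[(benzyloxy)methyl]-2-(hydroxymethyl)-6,8-dimethoxy-1,2,3,4-tetrahydronaphthalen-1-yl]-2-methoxyphenol | COc1cc([C@H]2c3c(cc(OC)c(OCc4ccccc4)c3OC)C[C@@H](COCc3ccccc3)[C@@H]2CO)ccc1O | intermediate
24 | (+)-8-methoxyisolariciresinol, 4-[(1S,2R,3R)-7-hydroxy-2,3-bis(hydroxymethyl)-6,8-dimethoxy-1,2,3,4-tetrahydronaphthalen-1-yl]-2-methoxyphenol | COc1cc([C@H]2c3c(cc(OC)c(O)c3OC)C[C@@H](CO)[C@@H]2CO)ccc1O | target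

## Step count and least certain steps

Total: 15 steps. Longest linear sequence: 13 steps (1 → 24 through steps 1, 2, 3, 5, 6, 7, 8, 10, 11, 12, 13, 14, 15); steps 4 and 9 are side branches.

**Step 13 (key step).** The most likely failure is poor facial selectivity at C1. As C1 pyramidalises, the incoming guaiacyl ring meets the C8 methoxy group, and a later transition state could prefer the pseudo-axial mode and give the 1,3-trans series. Slow ionisation of the carbinol, or capture of the quinone methide by a second molecule or by the amine, would lower conversion. C2 is not the concern, since it equilibrates. Fallback: give up the C1–C2 closure and close C1–C8a by known Friedel–Crafts chemistry, setting out from 11 and returning at 24.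
- Lemieux–Johnson cleavage of 11 gives the lactol F1.
- TEMPO/PhI(OAc)2 oxidises it to the (R)-β-arylmethyl-γ-butyrolactone F2.
- The lithium enolate of F2 (LiHMDS, THF, −78 °C) adds to commercial 4-(benzyloxy)-3-methoxybenzaldehyde anti to the β-substituent and gives the trans aldol F3 as carbinol epimers.
- TFA in CH2Cl2 at 0 °C ionises the carbinol. The trialkoxy ring closes at either of its two equivalent free positions through an all-equatorial chair, the classical closure that gives the all-trans aryltetralin lactone F4.
- LiAlH4 opens the lactone to the diol F5, and hydrogenolysis of its two aryl benzyl ethers gives 24.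

**Step 8.** Bromination could be diverted by the alkene (bromonium formation with participation of the neighbouring benzyl ether oxygen) or run on to a second ring bromination. Fallback: introduce bromine before the alkene exists, setting out from 3 and returning at 13.
- NBS in MeCN converts 3 into the bromo alcohol F6, and PBr3 gives the dibromide F7.
- Enolate 9 is alkylated with F7 under the conditions of step 5 to give the bromo imide F8.
- LiBH4 gives the bromo alcohol F9, and benzylation as in step 7 gives 13.

**Step 10.** The aryllithium 16 is flanked by two ortho substituents, so its addition to 15 may be slow. That would let benzylic deprotonation, butylation by 1-bromobutane or protonation on warming compete. Fallback: reverse the polarity of the coupling, setting out from 12 and returning at 17.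
- Vilsmeier–Haack formylation of 12 (POCl3, DMF) puts the aldehyde on the same ring position and gives the hindered aldehyde F10.
- Commercial 4-bromo-2-methoxyphenol is silylated to the silyl ether F11, which n-BuLi converts at −78 °C into the unhindered aryllithium F12.
- Addition of F12 to F10 gives 17.

**Step 12.** Fluoride makes a phenoxide para to an ionisable carbinol in a molecule that also holds an enolisable aldehyde. Premature loss of the carbinol hydroxyl, uncatalysed cyclisation without stereocontrol, or aldol condensation could erode 20 before it reaches step 13. Fallback: change the order so that the free phenol never coexists with the open-chain aldehyde, setting out from 19 and returning at 23.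
- The silyl ether 19 is cyclised through its diarylmethyl cation (same amine catalyst as its trifluoroacetate salt, the known SN1-type enamine alkylation by benzhydrols) to the silylated tetralin aldehyde F13.
- NaBH4 gives the silylated alcohol F14, and TBAF then gives 23.

## Further compounds

F1 | step 13 | (4R)-4-{[4-(benzyloxy)-3,5-dimethoxyphenyl]methyl}oxolan-2-ol (both anomers) | OC1C[C@@H](Cc2cc(OC)c(OCc3ccccc3)c(OC)c2)CO1
F2 | step 13 | (4R)-4-{[4-(benzyloxy)-3,5-dimethoxyphenyl]methyl}oxolan-2-one | O=C1C[C@@H](Cc2cc(OC)c(OCc3ccccc3)c(OC)c2)CO1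
F3 | step 13 | (3S,4R)-4-{[4-(benzyloxy)-3,5-dimethoxyphenyl]methyl}-3-{[4-(benzyloxy)-3-methoxyphenyl](hydroxy)methyl}oxolan-2-one (trans; both carbinol epimers) | O=C1OC[C@H](Cc2cc(OC)c(OCc3ccccc3)c(OC)c2)[C@H]1C(O)c1ccc(OCc2ccccc2)c(OC)c1
F4 | step 13 | all-trans 7-(benzyloxy)-9-[4-(benzyloxy)-3-methoxyphenyl]-6,8-dimethoxy-3a,4,9,9a-tetrahydronaphtho[2,3-c]furan-1(3H)-one (ring centres as in 24) | COc1cc([C@H]2c3c(cc(OC)c(OCc4ccccc4)c3OC)C[C@H]3COC(=O)[C@H]23)ccc1OCc1ccccc1
F5 | step 13 | [(1S,2R,3R)-7-(benzyloxy)-1-[4-(benzyloxy)-3-methoxyphenyl]-6,8-dimethoxy-1,2,3,4-tetrahydronaphthalene-2,3-diyl]dimethanol | COc1cc([C@H]2c3c(cc(OC)c(OCc4ccccc4)c3OC)C[C@@H](CO)[C@@H]2CO)ccc1OCc1ccccc1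
F6 | step 8 | [4-(benzyloxy)-2-bromo-3,5-dimethoxyphenyl]methanol | COc1cc(CO)c(Br)c(OC)c1OCc1ccccc1
F7 | step 8 | 4-(benzyloxy)-2-bromo-1-(bromomethyl)-3,5-dimethoxybenzene | COc1cc(CBr)c(Br)c(OC)c1OCc1ccccc1
F8 | step 8 | (4R)-4-benzyl-3-[(2S)-2-{[4-(benzyloxy)-2-bromo-3,5-dimethoxyphenyl]methyl}pent-4-enoyl]-1,3-oxazolidin-2-one | C=CC[C@@H](Cc1cc(OC)c(OCc2ccccc2)c(OC)c1Br)C(=O)N1[C@H](Cc2ccccc2)COC1=O
F9 | step 8 | (2S)-2-{[4-(benzyloxy)-2-bromo-3,5-dimethoxyphenyl]methyl}pent-4-en-1-ol | C=CC[C@@H](Cc1cc(OC)c(OCc2ccccc2)c(OC)c1Br)CO
F10 | step 10 | 3-(benzyloxy)-6-[(2S)-2-[(benzyloxy)methyl]pent-4-en-1-yl]-2,4-dimethoxybenzaldehyde | C=CC[C@@H](Cc1cc(OC)c(OCc2ccccc2)c(OC)c1C=O)COCc1ccccc1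
F11 | step 10 | (4-bromo-2-methoxyphenoxy)(tert-butyl)dimethylsilane | COc1cc(Br)ccc1O[Si](C)(C)C(C)(C)C
F12 | step 10 | {4-[(tert-butyldimethylsilyl)oxy]-3-methoxyphenyl}lithium | COc1cc([Li])ccc1O[Si](C)(C)C(C)(C)C
F13 | step 12 | (1S,2R,3R)-7-(benzyloxy)-3-[(benzyloxy)methyl]-1-{4-[(tert-butyldimethylsilyl)oxy]-3-methoxyphenyl}-6,8-dimethoxy-1,2,3,4-tetrahydronaphthalene-2-carbaldehyde | COc1cc([C@H]2c3c(cc(OC)c(OCc4ccccc4)c3OC)C[C@@H](COCc3ccccc3)[C@@H]2C=O)ccc1O[Si](C)(C)C(C)(C)C
F14 | step 12 | [(1S,2R,3R)-7-(benzyloxy)-3-[(benzyloxy)methyl]-1-{4-[(tert-butyldimethylsilyl)oxy]-3-methoxyphenyl}-6,8-dimethoxy-1,2,3,4-tetrahydronaphthalen-2-yl]methanol | COc1cc([C@H]2c3c(cc(OC)c(OCc4ccccc4)c3OC)C[C@@H](COCc3ccccc3)[C@@H]2CO)ccc1O[Si](C)(C)C(C)(C)C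
A1 | alternative 1 | 4-[(3-hydroxy-2,4-dimethoxyphenyl)(phenylsulfonyl)methyl]-2-methoxyphenol (racemic) | COc1cc(C(c2ccc(OC)c(O)c2OC)S(=O)(=O)c2ccccc2)ccc1O
A2 | alternative 1 | dimethyl itaconate | C=C(CC(=O)OC)C(=O)OC
A3 | alternative 1 | dimethyl (1S,2R,3R)-7-hydroxy-1-(4-hydroxy-3-methoxyphenyl)-6,8-dimethoxy-1,2,3,4-tetrahydronaphthalene-2,3-dicarboxylate | COc1cc([C@H]2c3c(cc(OC)c(O)c3OC)C[C@@H](C(=O)OC)[C@@H]2C(=O)OC)ccc1O
A4 | alternative 2 | trans-2,3-bis[(benzyloxy)methyl]-4-(phenylsulfonyl)cyclobutan-1-one (C4 epimers) | O=C1C(S(=O)(=O)c2ccccc2)[C@@H](COCc2ccccc2)[C@@H]1COCc1ccccc1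
A5 | alternative 2 | 3-(benzyloxy)-2,4-dimethoxy-6-(trimethylsilyl)phenyl trifluoromethanesulfonate | COc1cc([Si](C)(C)C)c(OS(=O)(=O)C(F)(F)F)c(OC)c1OCc1ccccc1
A6 | alternative 2 | trans-2,3-bis[(benzyloxy)methyl]-7-(benzyloxy)-6,8-dimethoxy-4-(phenylsulfonyl)-3,4-dihydronaphthalen-1(2H)-one (C4 epimers) | O=C1c2c(cc(OC)c(OCc3ccccc3)c2OC)C(S(=O)(=O)c2ccccc2)[C@@H](COCc2ccccc2)[C@@H]1COCc1ccccc1
A7 | alternative 3 | 3-(3-hydroxy-2,4-dimethoxyphenyl)-3-(4-mesyloxy-3-methoxyphenyl)-2-(oxetan-3-yl)propyl pivalate, C1 and C2 configured as in 24 | COc1cc([C@@H](c2ccc(OC)c(O)c2OC)[C@@H](COC(=O)C(C)(C)C)C2COC2)ccc1OS(C)(=O)=O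
A8 | alternative 3 | all-trans 7-hydroxy-3-(hydroxymethyl)-1-(4-mesyloxy-3-methoxyphenyl)-6,8-dimethoxy-2-(pivaloyloxymethyl)-1,2,3,4-tetrahydronaphthalene (configuration of 24) | COc1cc([C@H]2c3c(cc(OC)c(O)c3OC)C[C@@H](CO)[C@@H]2COC(=O)C(C)(C)C)ccc1OS(C)(=O)=O
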